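(The numbers in the tables are calculated from invented constants, noise included.)

Late in both earlier runs the ring readings stay flat within their scatter, so the late curve can be replaced by its mean.

| flask | substrate | temperature | remark | time |
|---|---|---|---|---|
| green | 0.10 M | 100 °C | the very flask that is asked about, followed so far |  |
| ochre | 0.050 M | 106 °C | run made earlier |  |
| flask | 0.10 M | 100 °C |  | 6.0 h |

| run | time / min | ring / % | substrate / % |
|---|---|---|---|
| green | 30.0 | 41.5 | 1.5 |
| green | 60.0 | 38.3 | 1.1 |
| green | 90.0 | 38.9 | 0 |
| green | 120 | 39.4 | 0 |
| green | 150 | 38.8 | 0 |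
| green | 180 | 38.2 | 0.9 |
| green | 240 | 38.3 | 0.4 |
| ochre | 3.00 | 41.3 | 47.8 |
| ochre | 6.00 | 51.2 | 22.2 |
| ochre | 8.00 | 51.4 | 12.9 |
| ochre | 12.0 | 51.1 | 4.9 |
| ochre | 15.0 | 52.2 | 4.9 |
| ochre | 20.0 | 51.9 | 0.6 |

(standard deviation of a reading: 1 percentage point)

- removed ring is counted in
- additions bring no volume worth counting

- summer: at 6.0 h add substrate, 50.0 % of the amount charged, then wait 3.0 h
- midnight: at 6.0 h take out 90 % of the ring then present, then wait 3.0 h
- dawn: change nothing and wait 3.0 h more
- spring: at 6.0 h raise the temperature by 15 K, then wait 3.0 h

* ring, in percent of the substrate first charged, at 6.0 h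
* which option adds most ring ("none" when 2 percentage points or less is all one gets) (summer / midnight / dawn / spring / none)
* ring present, with what was taken out counted in, in percent of the substrate first charged, after summer
* ring present, with what was taken out counted in, in percent of the substrate first charged, after midnight

In the green run the readings from 60.0 min on average 38.6 %, with a standard error of 0.41 percentage points. In the ochre run the last 3, from 12.0 min, average 51.7 %. The farthest reading lies 0.75 points from its mean, less than one scatter, so the means lose nothing you can read.

The green split is 1.59: the part of the charge that is not ring, per part of ring. The ochre split is 0.933. I read each as a first-order balance, thermodynamic control, whose split ignores the charge. Ochre ran both hotter and thinner, and I lay the difference on temperature, a wager these runs cannot test: the logarithm of the split falls by 0.0886 K⁻¹.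

Now turn the settings by hand. Time: the stretch reads flat, so I put ring at 6.0 h at 38.6 % and expect nothing worth counting from dawn. Charge: summer keeps the split on a larger charge, giving 58.0 %. Removal: midnight banks 34.8 %, and the rest splits again, for 60.0 %. Temperature: spring takes the split to 0.420 and ring to 70.4 %. That reckoned gain of 32 points is larger than summer's or midnight's, so my choice is spring.

The forecast gives 38.7 % (38 % to 39.5 %), 49.5 % for summer (44 % to 58 %), 64.3 % for midnight (58 % to 69 %) and about 43 % for spring, and it names midnight. It reads the plateaus as a balance second order in ring, since “a first-order equilibrium would need an implausible ~100 kJ/mol”. There our reckonings part.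

The flask gives 39.0 %, then 58.9 % after summer and 59.9 % after midnight. Spring is best at 26 points, more than midnight's 21 points, and short of my 32 points; dawn adds 0.066 points.

ring ⇌ isomer of the product (K = 1.46, k = 0.00172 s⁻¹, Ea = 107 kJ mol⁻¹, ΔH = −90.0 kJ mol⁻¹); substrate → ring (k = 0.00246 s⁻¹, Ea = 95.0 kJ mol⁻¹); 2 substrate ⇌ open dimer (K = 137 M⁻¹, k = 0.00116 M⁻¹ s⁻¹, Ea = 90.0 kJ mol⁻¹, ΔH = −35.0 kJ mol⁻¹); ring → over-reaction product (k = 3.81 × 10⁻⁷ s⁻¹, Ea = 126 kJ mol⁻¹); (constants at 100 °C) Beside ring at 360 min stands 56.9 % of isomer of the product. Take the same flask at 85 °C: the reckoning takes the split from 1.59 to 5.99 and so gives 14.3 % ring, and that neighbouring flask gives 16.1 % ring.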